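The route rests on cutting the C1''–C2'' bond of the geranyl ether, between the O-bound CH2 on the 4'-oxygen of ring B and the vinylic CH of the E-trisubstituted C2''=C3'' alkene. The key step exploits the 4'-O–CH2 carbon: its oxygen stabilises a radical, so this carbon can be carried as an aryloxyacetic acid. A dual nickel/iridium photoredox decarboxylative alkenylation expels CO2 and joins the unprotected (S)-flavanone acid with a geometrically pure C9 alkenyl iodide, giving the target directly. The precursor is (S)-naringenin 4'-O-acetic acid, whose C2 stereocentre comes from a rhodium-catalysed asymmetric 1,4-addition of an arylboronic acid to a chromone.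

Key step: step 7

Assumption: the sense of induction in step 5 is assigned from the quadrant model of the Hayashi–Miyaura reaction for (S)-biaryl bisphosphines; should the other face be attacked, the (R)-ligand is used and nothing else changes.

Step 1
Reactants: 1 6-methylhept-5-en-2-one
Product: 3 6-methylhept-5-en-1-yne, via enol phosphate 2 (not isolated)
Conditions: LDA (1.05 equiv), THF, −78 °C; ClP(O)(OEt)2, −78 °C to rt; then LDA (2.3 equiv), THF, −78 °C to rt; H2O
Reagents that add atoms: diethyl chlorophosphate CCOP(=O)(Cl)OCC (its atoms are kept only in intermediate 2)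
Why: Kinetic enolisation at the methyl group, O-phosphorylation and base-induced β-elimination of diethyl phosphate (enol phosphate route from a methyl ketone to a terminal alkyne) should give the 1-alkyne, since the trisubstituted alkene is inert to lithium amides.

Step 2
Reactants: 3 6-methylhept-5-en-1-yne
Product: 5 (E)-1-iodo-2,6-dimethylhepta-1,5-diene, via alkenylalane 4 (not isolated)
Conditions: Me3Al (2 equiv), Cp2ZrCl2 (0.2 equiv), CH2Cl2, 0 °C to rt; then I2, THF, −30 to 0 °C
Reagents that add atoms: trimethylaluminium C[Al](C)C; iodine II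
Why: Negishi zirconium-catalysed carboalumination adds CH3 and Al syn across the terminal alkyne with aluminium at C1, and iodinolysis of the C–Al bond with retention fixes the E geometry of the new trisubstituted alkene, while the remote trisubstituted alkene is too hindered to carbometalate.

Step 3
Reactants: 6 5,7-dihydroxy-4H-chromen-4-one
Product: 7 5,7-bis(benzyloxy)-4H-chromen-4-one
Conditions: BnBr (2.5 equiv), K2CO3 (3 equiv), n-Bu4NI (cat.), DMF, 70 °C
Reagents that add atoms: benzyl bromide BrCc1ccccc1
Why: Williamson ether synthesis, in which warm DMF overcomes the hydrogen bond of the chelated 5-OH and carbonate is not nucleophilic enough to open the pyrone ring.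

Step 4
Reactants: 8 4-hydroxyphenylboronic acid; 9 benzyl bromoacetate
Product: 10 [4-(2-benzyloxy-2-oxoethoxy)phenyl]boronic acid
Conditions: K2CO3 (2 equiv), acetone, reflux; dilute HCl work-up (pH 4)
Reagents that add atoms: none
Why: Williamson ether synthesis of the phenoxide with an activated α-bromo ester, the boronic acid being recovered from its boronate on mildly acidic work-up.

Step 5
Reactants: 7 5,7-bis(benzyloxy)-4H-chromen-4-one; 10 [4-(2-benzyloxy-2-oxoethoxy)phenyl]boronic acid
Product: 11 benzyl 2-{4-[(2S)-5,7-bis(benzyloxy)-4-oxo-3,4-dihydro-2H-chromen-2-yl]phenoxy}acetate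
Conditions: [Rh(OH)(cod)]2 (2.5 mol %), (S)-MeO-F12-BIPHEP (5.5 mol %), 10 (2 equiv), toluene/H2O (20:1), 30 °C
Reagents that add atoms: none
Why: In this Hayashi–Miyaura asymmetric 1,4-addition the aryl–Rh(I) species carbometalates C2=C3 of the chromone on the face left open by the (S)-biaryl bisphosphine (the face attacked in cyclohexenone with (S)-BINAP, which maps onto 2S here), and hydrolysis of the rhodium enolate without added base avoids retro-oxa-Michael racemisation.

Step 6
Reactants: 11 benzyl 2-{4-[(2S)-5,7-bis(benzyloxy)-4-oxo-3,4-dihydro-2H-chromen-2-yl]phenoxy}acetate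
Product: 12 2-{4-[(2S)-5,7-dihydroxy-4-oxo-3,4-dihydro-2H-chromen-2-yl]phenoxy}acetic acid
Conditions: H2 (1 atm), 10% Pd/C, EtOAc/THF, rt, stopped after uptake of 3 equiv H2
Reagents that add atoms: none
Why: Heterogeneous hydrogenolysis removes both aryl benzyl ethers and the benzyl ester in one operation before any alkene is present, because the three primary benzylic C–O bonds should cleave faster than the hindered secondary C2–O1 bond of ring C and the neutral medium leaves C2 untouched.

Step 7
Reactants: 12 2-{4-[(2S)-5,7-dihydroxy-4-oxo-3,4-dihydro-2H-chromen-2-yl]phenoxy}acetic acid; 5 (E)-1-iodo-2,6-dimethylhepta-1,5-diene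
Product: 13 (2S)-2-(4-{[(2E)-3,7-dimethylocta-2,6-dien-1-yl]oxy}phenyl)-5,7-dihydroxy-2,3-dihydro-4H-chromen-4-one (4'-O-geranylnaringenin)
Conditions: Ir[dF(CF3)ppy]2(dtbbpy)PF6 (2 mol %), NiCl2·glyme (10 mol %), dtbbpy (10 mol %), Cs2CO3 (0.5 equiv), 5 (2 equiv), degassed DMSO, 450 nm LEDs, 25 °C
Reagents that add atoms: none
Why: Blue-light-excited Ir(III) oxidises the caesium carboxylate of 12, loss of CO2 gives the oxygen-stabilised aryloxymethyl radical, Ni(0) inserts into the C–I bond of 5 with retention, the alkenyl–Ni(II) species captures the radical, and reductive elimination from Ni(III) forges the C1''–C2'' bond while Ir(II) returns Ni(I) to Ni(0). The closest known reaction type is the metallaphotoredox decarboxylative alkenylation of α-oxy carboxylic acids with vinyl halides, which gives allylic ethers. No ring is closed and no stereocentre is created: the E geometry is inherited from 5, because both organonickel steps are stereoretentive and an isolated trisubstituted alkene lies above the triplet energy of the sensitiser. The C2 stereocentre should survive because the only base present is the carboxylate itself, too weak to enolise C3 and trigger retro-oxa-Michael opening of ring C, and because the flavanone does not absorb at 450 nm. The step needs oxidation of the carboxylate in preference to the phenols, which is secured by keeping 5-OH (chelated to C4=O) and 7-OH protonated, since neutral acylphloroglucinol phenols lie beyond the oxidising power of the excited catalyst. The nucleophilic radical meets no electron-poor alkene, so capture by nickel should outrun addition to the two electron-rich alkenes.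

Compound list
1 | 6-methylhept-5-en-2-one | CC(=O)CCC=C(C)C | starting material
2 | diethyl 6-methylhepta-1,5-dien-2-yl phosphate | C=C(CCC=C(C)C)OP(=O)(OCC)OCC | intermediate
3 | 6-methylhept-5-en-1-yne | C#CCCC=C(C)C | intermediate
4 | [(E)-2,6-dimethylhepta-1,5-dien-1-yl]dimethylalane | CC(C)=CCC/C(C)=C/[Al](C)C | intermediate
5 | (E)-1-iodo-2,6-dimethylhepta-1,5-diene | CC(C)=CCC/C(C)=C/I | intermediate
6 | 5,7-dihydroxy-4H-chromen-4-one | O=c1ccoc2cc(O)cc(O)c12 | starting material
7 | 5,7-bis(benzyloxy)-4H-chromen-4-one | O=c1ccoc2cc(OCc3ccccc3)cc(OCc3ccccc3)c12 | intermediate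
8 | 4-hydroxyphenylboronic acid | OB(O)c1ccc(O)cc1 | starting material
9 | benzyl bromoacetate | O=C(CBr)OCc1ccccc1 | starting material
10 | [4-(2-benzyloxy-2-oxoethoxy)phenyl]boronic acid | OB(O)c1ccc(OCC(=O)OCc2ccccc2)cc1 | intermediate
11 | benzyl 2-{4-[(2S)-5,7-bis(benzyloxy)-4-oxo-3,4-dihydro-2H-chromen-2-yl]phenoxy}acetate | O=C(COc1ccc([C@@H]2CC(=O)c3c(OCc4ccccc4)cc(OCc4ccccc4)cc3O2)cc1)OCc1ccccc1 | intermediate
12 | 2-{4-[(2S)-5,7-dihydroxy-4-oxo-3,4-dihydro-2H-chromen-2-yl]phenoxy}acetic acid | O=C(O)COc1ccc([C@@H]2CC(=O)c3c(O)cc(O)cc3O2)cc1 | intermediate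
13 | (2S)-4'-O-geranylnaringenin | CC(C)=CCC/C(C)=C/COc1ccc([C@@H]2CC(=O)c3c(O)cc(O)cc3O2)cc1 | target

Total step count: 7. Longest linear sequence: 4 steps (6 → 7 → 11 → 12 → 13; the branch from 8 is equally long).

Steps most likely to fail

Step 7. The excited photocatalyst may be quenched by adventitious phenoxide oxidation. Nickel may be sequestered by the 5-hydroxy-4-keto chelate, iodine radicals may scramble the alkene geometry, or traces of excess base may racemise C2. The fallback sets out from 12 and forms the same bond without light, photocatalyst or base. Esterification of 12 with N-hydroxyphthalimide (DIC, THF, 0 °C to rt) gives the N-(acyloxy)phthalimide redox-active ester F1. A thermal nickel-catalysed reductive cross-electrophile coupling of F1 with 5 follows (NiBr2·glyme, dtbbpy, Zn dust, DMA, rt). It generates the same aryloxymethyl radical by single-electron reduction and comes back to the route at 13.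

Step 5. Insertion into the electron-rich 5,7-dialkoxychromone may be sluggish and lose out to protodeboronation. Facial selectivity may also be insufficient, or the enantiomeric purity may erode through reversible ring opening. The fallback sets out from 7 and 10 and separates bond formation from stereocontrol. An achiral cationic palladium(II) conjugate addition (Pd(OCOCF3)2, 2,2'-bipyridine, aqueous 1,2-dichloroethane, 60 °C) gives the racemic flavanone triester F2. A Noyori-type asymmetric transfer hydrogenation is then run as a kinetic resolution (Cp*RhCl[(R,R)-TsDPEN], HCO2H/Et3N, EtOAc, rt). It should reduce only the 2R enantiomer, to the cis-(2R,4R)-flavan-4-ol F3. The unreacted 2S ketone is separated by chromatography, which comes back to the route at 11.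

Step 6. Hydrogenolysis may run on into the benzylic C2–O1 bond of ring C or into the C4 ketone. The fallback removes every reductive step by changing the protecting-group set, and it sets out from 6 and 8. Treatment of 6 with MOMCl (NaH, DMF, 0 °C) gives 5,7-bis(methoxymethoxy)-4H-chromen-4-one F4. Alkylation of 8 with tert-butyl bromoacetate (K2CO3, acetone) gives [4-(2-tert-butoxy-2-oxoethoxy)phenyl]boronic acid F5. The rhodium conditions of step 5 join them to the (2S)-bis-MOM tert-butyl ester flavanone F6. Acidolysis (TFA/CH2Cl2/H2O, rt) cleaves both acetals and the ester before the acid-sensitive geranyl ether exists, which comes back to the route at 12.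

Further compounds
F1 | step 7 | 1,3-dioxoisoindolin-2-yl 2-{4-[(2S)-5,7-dihydroxy-4-oxo-3,4-dihydro-2H-chromen-2-yl]phenoxy}acetate | O=C(COc1ccc([C@@H]2CC(=O)c3c(O)cc(O)cc3O2)cc1)ON1C(=O)c2ccccc2C1=O
F2 | step 5 | racemic benzyl 2-{4-[5,7-bis(benzyloxy)-4-oxo-3,4-dihydro-2H-chromen-2-yl]phenoxy}acetate | O=C(COc1ccc(C2CC(=O)c3c(OCc4ccccc4)cc(OCc4ccccc4)cc3O2)cc1)OCc1ccccc1
F3 | step 5 | benzyl 2-{4-[(2R,4R)-5,7-bis(benzyloxy)-4-hydroxy-3,4-dihydro-2H-chromen-2-yl]phenoxy}acetate | O=C(COc1ccc([C@H]2C[C@@H](O)c3c(OCc4ccccc4)cc(OCc4ccccc4)cc3O2)cc1)OCc1ccccc1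
F4 | step 6 | 5,7-bis(methoxymethoxy)-4H-chromen-4-one | COCOc1cc(OCOC)c2c(=O)ccoc2c1
F5 | step 6 | [4-(2-tert-butoxy-2-oxoethoxy)phenyl]boronic acid | CC(C)(C)OC(=O)COc1ccc(B(O)O)cc1
F6 | step 6 | tert-butyl 2-{4-[(2S)-5,7-bis(methoxymethoxy)-4-oxo-3,4-dihydro-2H-chromen-2-yl]phenoxy}acetate | CC(C)(C)OC(=O)COc1ccc([C@@H]2CC(=O)c3c(OCOC)cc(OCOC)cc3O2)cc1
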